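**Strategy**

The trans O,O pair on the sp3 edge C5(OBz)–C6(OH) of the cyclohexa-1,3-diene ring (C1–C6) is read as a benzene oxide opened anti at C5 by benzoate. The precursor is the achiral valence tautomer of that oxide, 3-(benzoyloxymethyl)oxepin. In the key step the seven-membered oxepin contracts by 6π electrocyclisation to the carbocycle (new C5–C6 bond); the two oxide enantiomers interconvert through the oxepin, and a chiral (salen)Co benzoate opens only one. One operation thus delivers the six-membered ring, both stereocentres and the C5 ester. The oxepin is made from benzoic acid by Birch reduction, epoxidation, bromination and double dehydrobromination.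

Key step: step 7

Remark (numbering): in 10 the ring carbon bearing CH2OBz is C1, the diene is C1=C2–C3=C4, C5 bears OBz and C6 bears OH; the same locants are used for the ring carbons of all precursors.

Remark (assumption): the sense of induction of the (salen)Co catalyst on an arene oxide is not known; the (S,S)-ligand is written, and the (R,R)-ligand is taken instead if a pilot run shows the opposite sense.

**Route**

Step 1
Reactants: 1 benzoic acid
Product: 2 cyclohexa-2,5-diene-1-carboxylic acid
Conditions: Na, NH3(l), EtOH, −78 °C; NH4Cl; aq. HCl
Reagents that add atoms: none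
Why: Birch reduction of a benzoate, in which the carboxylate stabilises charge at the ipso and para carbons, so protonation there should give the unconjugated 2,5-diene with the carboxyl group on the sp3 carbon.

Step 2
Reactants: 2 cyclohexa-2,5-diene-1-carboxylic acid
Product: 3 (cyclohexa-2,5-dien-1-yl)methanol
Conditions: LiAlH4, Et2O, 0 °C → rt
Reagents that add atoms: none
Why: LiAlH4 reduction of a carboxylic acid to the primary alcohol; the isolated alkenes of the skipped diene are inert to hydride.

Step 3
Reactants: 3 (cyclohexa-2,5-dien-1-yl)methanol
Product: 4 (cyclohexa-2,5-dien-1-yl)methyl benzoate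
Conditions: BzCl, Et3N, DMAP (cat.), CH2Cl2, 0 °C
Reagents that add atoms: benzoyl chloride, O=C(Cl)c1ccccc1
Why: DMAP-catalysed acylation of an unhindered primary alcohol.

Step 4
Reactants: 4 (cyclohexa-2,5-dien-1-yl)methyl benzoate
Product: 5 (7-oxabicyclo[4.1.0]hept-3-en-2-yl)methyl benzoate (racemic cis/trans mixture)
Conditions: mCPBA (0.95 equiv), CH2Cl2, 0 °C
Reagents that add atoms: mCPBA, O=C(OO)c1cccc(Cl)c1
Why: Prilezhaev epoxidation of one of two enantiotopic cis-alkenes with a slight deficit of peracid; every stereocentre formed here is erased in step 6, so no control is needed.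

Step 5
Reactants: 5 (7-oxabicyclo[4.1.0]hept-3-en-2-yl)methyl benzoate
Product: 6 (3,4-dibromo-7-oxabicyclo[4.1.0]heptan-2-yl)methyl benzoate (trans-dibromide, diastereomer mixture)
Conditions: Br2 (1.0 equiv), CH2Cl2, −78 °C
Reagents that add atoms: bromine, BrBr
Why: Anti addition of bromine through a bromonium ion with trans-diaxial opening, which in the half-chair with a pseudo-equatorial C1 side chain should place the C6 bromine anti to C1–H, as the next step requires.

Step 6
Reactants: 6 (3,4-dibromo-7-oxabicyclo[4.1.0]heptan-2-yl)methyl benzoate
Product: 8 (oxepin-3-yl)methyl benzoate, via racemic benzene oxide 7 (not isolated)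
Conditions: DBU (3 equiv), THF, 0 °C → rt; cold filtration through basic alumina
Reagents that add atoms: none
Why: Twofold E2 dehydrobromination by an amidine base (the classical benzene oxide/oxepin synthesis from a dibromocyclohexene oxide) gives the benzene oxide, which opens by 6π electrocyclic valence isomerisation to the oxepin; the benzoate is inert to DBU.

Step 7
Reactants: 8 (oxepin-3-yl)methyl benzoate; 1 benzoic acid
Product: 10 [(5R,6R)-5-(benzoyloxy)-6-hydroxycyclohexa-1,3-dien-1-yl]methyl benzoate, via (1R,6S)-benzene oxide 9 (not isolated)
Conditions: (S,S)-(salen)Co(III)O2CPh (5 mol %; salen = N,N′-bis(3,5-di-tert-butylsalicylidene)-1,2-cyclohexanediamine; preformed from the Co(II) complex, PhCO2H and air), PhCO2H (1.05 equiv), iPr2NEt (1.0 equiv), TBME, 0 °C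
Reagents that add atoms: benzoic acid (compound 1), O=C(O)c1ccccc1
Why: Proposed new method: oxepin 8 closes reversibly by thermal disrotatory 6π electrocyclisation (oxepin C2–C7 bond, which becomes C6–C5 of 10) to either enantiomer of the benzene oxide, a ring contraction that creates the six-membered carbocycle and a fused oxirane, and this equilibrium should be far faster than any bimolecular ring opening, so that the racemate is a single dynamic pool. One (salen)Co(III) centre binds the oxirane oxygen of 9 while a second cobalt carboxylate delivers benzoate to C5 from the face opposite to that oxygen (SN2), and the antipode of 9 returns to 8. The closest known reaction type is the (salen)Co-catalysed opening of meso and of racemic terminal epoxides by carboxylic acids, which has not been applied as a dynamic kinetic resolution to an arene oxide. C6 keeps its C–O bond, so its configuration is the catalyst's choice between the two enantiomers of the oxide, and C5 is set by inversion, which makes the trans relation a consequence of mechanism. Attack at C5 and not at C6 is secured by the substrate, since C6 is shielded by the CH2OBz branch on C1 and C5–O cleavage places the developing charge on a pentadienyl unit that ends at substituted C1; only in 9 does this position coincide with the carbon the catalyst prefers (matched case). The step must also outrun hydride-shift aromatisation to a phenol, for which the amine-buffered acid, the ether solvent and 0 °C are chosen.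

**Compound list**

1 | benzoic acid | O=C(O)c1ccccc1 | starting material
2 | cyclohexa-2,5-diene-1-carboxylic acid | OC(=O)C1C=CCC=C1 | intermediate
3 | (cyclohexa-2,5-dien-1-yl)methanol | OCC1C=CCC=C1 | intermediate
4 | (cyclohexa-2,5-dien-1-yl)methyl benzoate | O=C(OCC1C=CCC=C1)c1ccccc1 | intermediate
5 | (7-oxabicyclo[4.1.0]hept-3-en-2-yl)methyl benzoate, racemic mixture of cis and trans isomers (no configuration defined) | O=C(OCC1C=CCC2OC12)c1ccccc1 | intermediate
6 | (3,4-dibromo-7-oxabicyclo[4.1.0]heptan-2-yl)methyl benzoate, trans-dibromide, racemic diastereomer mixture | O=C(OCC1C(Br)C(Br)CC2OC12)c1ccccc1 | intermediate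
7 | (7-oxabicyclo[4.1.0]hepta-2,4-dien-2-yl)methyl benzoate, racemic benzene oxide (both enantiomers, not isolated) | O=C(OCC1=CC=CC2OC12)c1ccccc1 | intermediate
8 | (oxepin-3-yl)methyl benzoate, achiral; handled as the equilibrating valence-tautomer pair with 7 | O=C(OCC1=COC=CC=C1)c1ccccc1 | intermediate
9 | [(1R,6S)-7-oxabicyclo[4.1.0]hepta-2,4-dien-2-yl]methyl benzoate, the reacting enantiomer of the benzene oxide (not isolated) | O=C(OCC1=CC=C[C@@H]2O[C@H]12)c1ccccc1 | intermediate
10 | [(5R,6R)-5-(benzoyloxy)-6-hydroxycyclohexa-1,3-dien-1-yl]methyl benzoate (trans) | O=C(OCC1=CC=C[C@@H](OC(=O)c2ccccc2)[C@@H]1O)c1ccccc1 | target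

**Totals**

Total step count: 7. Longest linear sequence: 7 steps.

**Steps most likely to fail**

1. Step 7 (proposed new method). What may go wrong: Lewis acid-induced C–O ionisation followed by hydride shift turns the oxide into a phenol faster than benzoate attacks. The catalyst may also fail to discriminate between the equilibrating enantiomers or between the two oxirane carbons. Fallback with known chemistry: it sets out from 8. Uncatalysed trans-opening of the equilibrating oxide by tetrabutylammonium benzoate buffered with benzoic acid in MeCN (SN2 opening of a vinyl epoxide by a carboxylate) should give the racemic trans-hydroxy benzoate F1. A lipase-catalysed kinetic resolution follows (immobilised Candida antarctica lipase B, vinyl acetate, TBME; the lipase is screened so that the (5S,6S)-alcohol is the one acetylated). The (5S,6S)-acetate F2 is removed by chromatography, and the alcohol left behind is 10, where the fallback returns to the route.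

2. Step 6. What may go wrong: the amidine base may be too weak to complete the second E2 at the unactivated tertiary C1–H before the intermediate allylic bromide is lost to substitution, and alkoxide bases strong enough for it would cleave the benzoate. Fallback: it sets out from 3 and changes the protecting group so that the classical alkoxide elimination can be used. TBSCl and imidazole give tert-butyl(cyclohexa-2,5-dien-1-ylmethoxy)dimethylsilane F3. mCPBA gives the monoepoxide F4 and Br2 the dibromide F5. KOtBu in THF at −20 → 0 °C gives tert-butyldimethyl(oxepin-3-ylmethoxy)silane F6, and TBAF gives (oxepin-3-yl)methanol F7. Benzoylation under the conditions of step 3 returns to the route at 8.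

3. Step 4. What may go wrong: the two alkenes are equally reactive, so over-oxidation to the bis-epoxide alongside unreacted diene lowers the yield of the monoepoxide. Fallback: it sets out from 4 and reverses the order of the two additions. One equivalent of Br2 at −78 °C gives (4,5-dibromocyclohex-2-en-1-yl)methyl benzoate F8, in which only one alkene is left. Epoxidation with mCPBA then returns to the route at 6.

**Further compounds**

F1 | step 7 | racemic trans-[5-(benzoyloxy)-6-hydroxycyclohexa-1,3-dien-1-yl]methyl benzoate (relative configuration shown) | O=C(OCC1=CC=C[C@@H](OC(=O)c2ccccc2)[C@@H]1O)c1ccccc1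
F2 | step 7 | [(5S,6S)-6-acetoxy-5-(benzoyloxy)cyclohexa-1,3-dien-1-yl]methyl benzoate | O=C(OCC1=CC=C[C@H](OC(=O)c2ccccc2)[C@H]1OC(C)=O)c1ccccc1
F3 | step 6 | tert-butyl(cyclohexa-2,5-dien-1-ylmethoxy)dimethylsilane | CC(C)(C)[Si](C)(C)OCC1C=CCC=C1
F4 | step 6 | tert-butyldimethyl[(7-oxabicyclo[4.1.0]hept-3-en-2-yl)methoxy]silane, racemic cis/trans mixture | CC(C)(C)[Si](C)(C)OCC1C=CCC2OC12
F5 | step 6 | tert-butyl[(3,4-dibromo-7-oxabicyclo[4.1.0]heptan-2-yl)methoxy]dimethylsilane, trans-dibromide, diastereomer mixture | CC(C)(C)[Si](C)(C)OCC1C(Br)C(Br)CC2OC12
F6 | step 6 | tert-butyldimethyl(oxepin-3-ylmethoxy)silane | CC(C)(C)[Si](C)(C)OCC1=COC=CC=C1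
F7 | step 6 | (oxepin-3-yl)methanol | OCC1=COC=CC=C1
F8 | step 4 | (4,5-dibromocyclohex-2-en-1-yl)methyl benzoate, trans-dibromide, diastereomer mixture | O=C(OCC1C=CCC(Br)C1Br)c1ccccc1
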